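A small charge of free catalyst, 50 µM, works through a racemate, and the two mirror-image substrates leave at different speeds.

| flask | left-handed substrate | right-handed substrate | gas | free catalyst | remark | time |
|---|---|---|---|---|---|---|
| amber | 0.050 M | 0.050 M | 2 mM (held) | 50 µM | the very flask that is asked about, followed so far |  |
| ochre | 0.034 M | 0.034 M | 2 mM (held) | 50 µM | run made earlier |  |
| flask | 0.050 M | 0.050 M | 2.0 mM (held) | 50 µM |  | 2.0 min |

- amber (time / s: left-handed product / %, right-handed product / %, left-handed substrate / %): 10.0: 2, 2, 47; 15.0: 5, 0, 48; 20.0: 4, 0, 47
- ochre (time / s: left-handed product / %, right-handed product / %, left-handed substrate / %): 10.0: 1, 1, 46; 15.0: 4, 1, 45; 40.0: 11, 2, 39; 80.0: 21, 6, 31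

(scatter of a reading: 1.5 percentage points)

- free catalyst is single-handed; left-handed substrate and right-handed substrate are mirror images of each other, charged as a racemate, each of them at the stated concentration
- at the start none of the gas is in solution

1. left-handed product present at 2.0 min, in percent of the left-handed substrate and right-handed substrate together charged
2. right-handed product present at 2.0 min, in percent of the left-handed substrate and right-handed substrate together charged
3. concentration of partner at 2.0 min, in M

My scale starts from the symmetric case, where both substrates fall alike and the selectivity factor is 1. I defined that factor as the logarithm of the fraction of left-handed substrate remaining over the same logarithm for right-handed substrate. Counting each product as taken from its own substrate, the last ochre reading gives 4.26, a reading that carries the scatter.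

For the asked flask I then reckoned rates, assuming each substrate falls pseudo-first-order and the left-handed one keeps the ochre pace, 0.00681 s⁻¹. Unslowed for 2.0 min, the left-handed rate would make 40.9% and the right-handed rate, divided by the factor, 9.59%. In my reckoning the left-handed rate ended at 0.442 of its start against 0.826 for the right-handed rate, so it sank further. Averaged over the run, those slowings are factors of 0.683 and 0.910. I therefore committed to 27.9% and 8.72%. Partner I read as the gas once in solution, so I put it just under the saturation, 2.0 mM.

The forecast said 25%, 7.5% and 0.032 M, with “partner forms 1:1 with total product”. My products stood higher, my partner far lower.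

The flask gave 25.0% left-handed product, 7.68% right-handed product and 0.00185 M of partner.

    gas ⇌ partner, rate k1*(csat - [partner]) (kL = 1.50 s⁻¹)
    free catalyst + right-handed substrate ⇌ catalyst intermediate B (K = 6.70 M⁻¹, k = 57000 M⁻¹ s⁻¹)
    free catalyst + left-handed substrate ⇌ catalyst intermediate A (K = 10.0 M⁻¹, k = 4700 M⁻¹ s⁻¹)
    partner + catalyst intermediate B → free catalyst + right-handed product (k = 3800 M⁻¹ s⁻¹)
    partner + catalyst intermediate A → free catalyst + left-handed product (k = 11000 M⁻¹ s⁻¹)

In this flask, at 2.00 min, partner was made 1.00 times as fast as it was used up, each step taken net. The factor 4.26 turns this flask's 50% of left-handed substrate left into 7.51% right-handed product, against the 7.68% found. The neighbour charged with 2.0 × 10⁻⁴ M of free catalyst kept 5.6% of its left-handed substrate at 2.00 min, which by the same factor means 24.6% right-handed product, and it held 25.0%.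

(The readings come from a simulation with constants of no real substance, noise included.)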